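**Retrosynthetic overview**
- Enabling feature: the only ring, C1(=O)–C2(OH)=C3(chain)–C4(=O)–C5(OH)=C6(H), is the bis-enol of a cyclohexane-1,2,4,5-tetraone. Two vicinal dicarbonyl pairs (C1/C2 and C4/C5) are bridged by C3 and C6, each flanked by two carbonyl groups and so a natural enolate carbon.
- Key disconnection: cut C2–C3 and C1–C6 together. C1/C2 become diethyl oxalate (1,2-dielectrophile). C6–C5–C4–C3 plus the side chain become acyclic (E)-tricos-18-ene-2,3-dione (1,4-dinucleophile). A one-pot double Claisen condensation gives the ring, all four oxygens and the final oxidation level, with no protecting group and no redox step.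
- The C4–C5 bond joins two carbonyl carbons of like polarity. It comes from 1-ethoxyvinyllithium (an acyl anion equivalent) and a C21 Weinreb amide.
- The E-alkene comes from a Julia–Kocienski olefination of a C16 aldehyde (from 16-hexadecanolide) with a C5 phenyltetrazolyl sulfone.
- Ring order: there is one ring, and it is closed in the last step.

Key step: step 7

Remark on the chemistry: swapping the OH and C=O roles within C1/C2 and C4/C5 of 17 gives the same compound under mirror numbering, so it does not matter which oxalate carbon bonds to C3 and which to C6.

Step 1
Reactants: 1 1-phenyl-1H-tetrazole-5-thiol; 2 1-bromopentane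
Product: 3 5-(pentylsulfanyl)-1-phenyl-1H-tetrazole
Conditions: K2CO3, acetone, reflux
Reagents that add atoms: none
Why: SN2 S-alkylation of the soft, acidic tetrazolethiolate with a primary bromide is fast and selective for sulfur.

Step 2
Reactants: 3 5-(pentylsulfanyl)-1-phenyl-1H-tetrazole
Product: 4 5-(pentane-1-sulfonyl)-1-phenyl-1H-tetrazole
Conditions: 30% aq H2O2, (NH4)6Mo7O24·4H2O (cat.), EtOH, 0 °C to rt
Reagents that add atoms: hydrogen peroxide, OO
Why: Molybdate-catalysed peroxide oxidation of a sulfide to the sulfone is the standard entry to Julia–Kocienski reagents, and 3 holds nothing else that can be oxidised.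

Step 3
Reactants: 5 16-hexadecanolide (oxacycloheptadecan-2-one)
Product: 6 16-hydroxy-N-methoxy-N-methylhexadecanamide
Conditions: MeNH(OMe)·HCl, i-PrMgCl, THF, −20 to 0 °C; aq NH4Cl
Reagents that add atoms: N,O-dimethylhydroxylamine hydrochloride, CNOC.Cl
Why: Weinreb amide synthesis by aminolysis with the chloromagnesium amide opens the strain-free macrolactone like an ordinary ester and frees the C16 alcohol without a protecting group.

Step 4
Reactants: 6 16-hydroxy-N-methoxy-N-methylhexadecanamide
Product: 7 N-methoxy-N-methyl-16-oxohexadecanamide
Conditions: TEMPO (cat.), PhI(OAc)2, CH2Cl2, rt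
Reagents that add atoms: none
Why: Oxoammonium-mediated oxidation of a primary alcohol stops at the aldehyde in anhydrous CH2Cl2 and leaves the Weinreb amide untouched.

Step 5
Reactants: 4 5-(pentane-1-sulfonyl)-1-phenyl-1H-tetrazole; 7 N-methoxy-N-methyl-16-oxohexadecanamide
Product: 9 (E)-N-methoxy-N-methylhenicos-16-enamide, via potassiated sulfone 8 (not isolated)
Conditions: 4, KN(SiMe3)2, DME, −60 °C; then 7, −60 °C to rt; aq NH4Cl
Reagents that add atoms: none
Why: Julia–Kocienski olefination, in which the potassiated phenyltetrazolyl sulfone adds to the unhindered aldehyde through an open transition state in the polar solvent to give mainly the anti beta-alkoxy sulfone, whose Smiles rearrangement and stereospecific anti elimination set the E geometry of C16=C17, while the Weinreb amide is far less electrophilic than the aldehyde at low temperature.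

Step 6
Reactants: 9 (E)-N-methoxy-N-methylhenicos-16-enamide; 10 ethyl vinyl ether
Product: 13 (E)-tricos-18-ene-2,3-dione, via 1-ethoxyvinyllithium 11 (not isolated), via ethoxy enone 12 (not isolated)
Conditions: 10 (excess), t-BuLi, THF, −78 to 0 °C; then 9, −78 to 0 °C; then 1 M HCl, THF, rt
Reagents that add atoms: water, O
Why: Weinreb ketone synthesis with an acyl anion equivalent (polarity reversal), in which lithiated ethyl vinyl ether adds only once because the chelated tetrahedral adduct survives until the quench, and dilute acid then hydrolyses the enol ether of 12 to the second ketone without touching the isolated E-alkene.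

Step 7
Reactants: 13 (E)-tricos-18-ene-2,3-dione; 14 diethyl oxalate
Product: 17 2,5-dihydroxy-3-[(E)-nonadec-14-en-1-yl]cyclohexa-2,5-diene-1,4-dione, via trioxo ester 15 (not isolated), via disodium salt 16 (not isolated)
Conditions: NaOEt (3 equiv), 14 (1.2 equiv), EtOH–THF, Ar, 0 °C, slow addition of 13; then 60 °C; then 1 M HCl
Reagents that add atoms: none
Why: Proposed new method: ethoxide enolises the methyl group of 13 (future ring C6), which is acylated by 14 in a crossed Claisen condensation to give 15 as its enolate, then the C6 methylene of 15 (future ring C3) is enolised towards the neighbouring ketone and attacks the remaining ester carbon, ethoxide leaves, and two deprotonations give the dianion 16, which HCl turns into 17. The closest known reaction types are the double Claisen condensation of dialkyl ketones with diethyl oxalate to cyclopentane-1,2,4-triones, the base-induced cyclisation of 5-oxo esters to cyclohexane-1,3-diones and, in nature, the head-to-tail double Claisen union of two arylpyruvate units that builds fungal terphenylquinones; new is that an enolisable aliphatic 1,2-diketone serves as the four-carbon 1,4-dinucleophile, so that the product is born at the quinone oxidation level. The ring closes in a 6-(enolendo)-exo-trig acylation, whereas the rival aldol closure of the same enolate onto C2 of 15 would be a disfavoured 5-(enolendo)-exo-trig process on a carbonyl that is already masked as an enolate. No stereocentre is formed, and the remote E-alkene, isolated from every acidic position, is not touched by alkoxide. The selectivity needed is acylation over self-aldol addition of the electrophilic diketone: aldol additions stay reversible under alkoxide, each acylation is pulled forward by deprotonation of its product, and 16, a doubly vinylogous carboxylate dianion, is the thermodynamic sink of the whole manifold, while slow addition of 13 to premixed base and oxalate keeps free diketone scarce. Regiochemistry is not an issue, because both alpha-carbons of 13 end up bonded to the same oxalyl unit whichever reacts first.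

**Compound list**
1 | 1-phenyl-1H-tetrazole-5-thiol | Sc1nnnn1-c1ccccc1 | starting material
2 | 1-bromopentane | CCCCCBr | starting material
3 | 5-(pentylsulfanyl)-1-phenyl-1H-tetrazole | CCCCCSc1nnnn1-c1ccccc1 | intermediate
4 | 5-(pentane-1-sulfonyl)-1-phenyl-1H-tetrazole | CCCCCS(=O)(=O)c1nnnn1-c1ccccc1 | intermediate
5 | 16-hexadecanolide (oxacycloheptadecan-2-one) | O=C1CCCCCCCCCCCCCCCO1 | starting material
6 | 16-hydroxy-N-methoxy-N-methylhexadecanamide | CON(C)C(=O)CCCCCCCCCCCCCCCO | intermediate
7 | N-methoxy-N-methyl-16-oxohexadecanamide | CON(C)C(=O)CCCCCCCCCCCCCCC=O | intermediate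
8 | potassium salt of sulfone 4, carbanion at C1 of the pentyl chain (not isolated) | CCCC[CH-]S(=O)(=O)c1nnnn1-c1ccccc1.[K+] | intermediate
9 | (E)-N-methoxy-N-methylhenicos-16-enamide | CCCC/C=C/CCCCCCCCCCCCCCC(=O)N(C)OC | intermediate
10 | ethyl vinyl ether | C=COCC | starting material
11 | 1-ethoxyvinyllithium (not isolated) | [Li]C(=C)OCC | intermediate
12 | (E)-2-ethoxytricosa-1,18-dien-3-one (not isolated) | CCCC/C=C/CCCCCCCCCCCCCCC(=O)C(=C)OCC | intermediate
13 | (E)-tricos-18-ene-2,3-dione | CCCC/C=C/CCCCCCCCCCCCCCC(=O)C(C)=O | intermediate
14 | diethyl oxalate | CCOC(=O)C(=O)OCC | starting material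
15 | ethyl (E)-2,4,5-trioxopentacos-20-enoate, present as its sodium enolate (not isolated) | CCCC/C=C/CCCCCCCCCCCCCCC(=O)C(=O)CC(=O)C(=O)OCC | intermediate
16 | disodium 3-[(E)-nonadec-14-en-1-yl]-1,4-benzoquinone-2,5-diolate (not isolated) | CCCC/C=C/CCCCCCCCCCCCCC1=C([O-])C(=O)C=C([O-])C1=O.[Na+].[Na+] | intermediate
17 | 2,5-dihydroxy-3-[(E)-nonadec-14-en-1-yl]cyclohexa-2,5-diene-1,4-dione | CCCC/C=C/CCCCCCCCCCCCCC1=C(O)C(=O)C=C(O)C1=O | target

Total step count: 7. Longest linear sequence: 5 (steps 3 to 7).

**Steps most likely to fail**

(1) Step 7, the proposed new method.
- What may go wrong: the diketone may be used up by self-aldol oligomerisation or by an alkoxide-induced benzilic-type rearrangement before it is acylated. The sequence may stall at the open-chain stage, because the chelated enolate holds the ester away from the nucleophilic carbon. The product dianion may also be ethoxalylated a second time at ring C6.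
- Fallback: it sets out from 13 and comes back at 17. It separates the two C–C bond formations, uses only known reaction types, and never lets a free 1,2-diketone meet base in a bimolecular setting.
- Monoketalisation of the less hindered C2 carbonyl of 13 (HC(OMe)3, MeOH, cat. p-TsOH, rt) should give (E)-2,2-dimethoxytricos-18-en-3-one F1, whose only enolisable position is the C4 methylene.
- Crossed Claisen condensation of this ketone with 14 (NaOEt, EtOH–THF) should give ethyl 5,5-dimethoxy-3-[(E)-nonadec-14-en-1-yl]-2,4-dioxohexanoate F2, in which C3 is configurationally labile and largely enolised.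
- Aqueous CF3CO2H in CH2Cl2 should unmask ethyl 3-[(E)-nonadec-14-en-1-yl]-2,4,5-trioxohexanoate F3.
- NaOEt in EtOH–THF then closes the ring from the methyl group onto the ester (the known cyclisation of a 5-oxo ester to a cyclohexane-1,3-dione), and HCl releases 17.

(2) Step 5.
- What may go wrong: addition of the sulfonyl carbanion to an unbranched aldehyde may show weak anti selectivity, which would erode the E geometry. The carbanion may also condense with itself or attack the Weinreb amide.
- Fallback: it sets out from 7 and comes back at 9. It replaces sulfone chemistry by a geminal dichromium alkylidenation (Takai–Utimoto olefination), whose E preference arises in the elimination step and which tolerates amides.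
- Diiodomethane is deprotonated with NaN(SiMe3)2 (THF, −78 °C) and alkylated with 1-iodobutane to give 1,1-diiodopentane F4.
- This diiodide, CrCl2 (divalent chromium) and DMF in THF at rt should convert 7 directly into 9.

(3) Step 6.
- What may go wrong: incomplete lithiation of the vinyl ether would leave t-BuLi free to add to the amide. The acidic hydrolysis may also trigger self-condensation of the freshly released diketone.
- Fallback: it sets out from 9 and comes back at 13. It uses a dithiane as the masked acetyl anion, and the second carbonyl is released oxidatively instead of by acid hydrolysis.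
- 2-Methyl-1,3-dithiane and n-BuLi (THF, −30 °C) give 2-lithio-2-methyl-1,3-dithiane F5.
- Acylation of this anion by 9 should give (E)-1-(2-methyl-1,3-dithian-2-yl)henicos-16-en-1-one F6.
- Brief treatment with PhI(O2CCF3)2 in aqueous MeCN at 0 °C should remove the dithiane faster than the isolated alkene can react, which gives 13.

**Further compounds**
F1 | step 7 | (E)-2,2-dimethoxytricos-18-en-3-one | CCCC/C=C/CCCCCCCCCCCCCCC(=O)C(C)(OC)OC
F2 | step 7 | ethyl 5,5-dimethoxy-3-[(E)-nonadec-14-en-1-yl]-2,4-dioxohexanoate | CCCC/C=C/CCCCCCCCCCCCCC(C(=O)C(=O)OCC)C(=O)C(C)(OC)OC
F3 | step 7 | ethyl 3-[(E)-nonadec-14-en-1-yl]-2,4,5-trioxohexanoate | CCCC/C=C/CCCCCCCCCCCCCC(C(=O)C(=O)OCC)C(=O)C(C)=O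
F4 | step 5 | 1,1-diiodopentane | CCCCC(I)I
F5 | step 6 | 2-lithio-2-methyl-1,3-dithiane | [Li]C1(C)SCCCS1
F6 | step 6 | (E)-1-(2-methyl-1,3-dithian-2-yl)henicos-16-en-1-one | CCCC/C=C/CCCCCCCCCCCCCCC(=O)C1(C)SCCCS1
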